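**Plan**

- Retrosynthesis: the (E)-alkene of the linker is cut first (cross-metathesis) into vinylchromene 8 and (S)-butenylchromene 10. The bond from the stereocentre to its vinyl group is cut next (hydrovinylation of 8 with ethylene), so both halves come from 8.
- 8 comes from bromochromene 6 (C6–vinyl bond, Suzuki–Miyaura). In 6 the pyran bonds C4–C4a and C2–C3 are cut: C3/C4 leave as acetylene and C2 is carried as a carboxylic acid derivative of an aryl ether made from 4-bromo-3-methoxyphenol.
- Forward order: aryl ether acid → redox-active ester → pyran ring by radical annulation with acetylene → vinyl group → stereocentre → union of the two halves.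
- Enabling feature: in each pyran ring C2 is fully substituted and bonded to the ether oxygen O1, so it can be a tertiary α-aryloxyalkyl radical; C3=C4 is an unsubstituted two-carbon bridge; C4a is the free arene carbon ortho to O1 and para to the C7 methoxy group. Both halves are the same 7-methoxy-2,2-dimethyl-2H-chromen-6-yl unit, so one annulation supplies both pyran rings.
- Stereochemistry: the (S) centre comes from ligand-controlled Ni-catalysed asymmetric hydrovinylation (step 5); the (E) alkene comes from thermodynamic control in the cross-metathesis (step 6).

Key step: step 3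

Assumption: in step 5 the phosphoramidite enantiomer is the one that delivers the (S)-alkene; the sense of induction is to be confirmed on a first small run, and the mirror-image ligand is used if it proves opposite.

**Route**

Step 1
Reactants: 1 4-bromo-3-methoxyphenol; 2 2-bromo-2-methylpropanoic acid
Product: 3 2-(4-bromo-3-methoxyphenoxy)-2-methylpropanoic acid
Conditions: NaOH (powder, 5 equiv), 2 (2 equiv), butan-2-one, 50 °C; then aq. HCl
Reagents that add atoms: none
Why: Williamson-type O-alkylation of the sodium phenoxide by the α-bromo carboxylate, the standard entry to fibrate-type 2-aryloxy-2-methylpropanoic acids; excess base keeps the acid as its carboxylate so only the phenoxide oxygen is alkylated.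

Step 2
Reactants: 3 2-(4-bromo-3-methoxyphenoxy)-2-methylpropanoic acid
Product: 4 1,3-dioxoisoindolin-2-yl 2-(4-bromo-3-methoxyphenoxy)-2-methylpropanoate
Conditions: N-hydroxyphthalimide, DIC, DMAP (cat.), CH2Cl2, 0 °C to rt
Reagents that add atoms: N-hydroxyphthalimide, O=C1c2ccccc2C(=O)N1O
Why: Carbodiimide (Steglich-type) esterification, routine for turning hindered 2-aryloxyisobutyric acids into N-acyloxyphthalimides (redox-active esters); the aryl bromide and the ethers are inert.

Step 3
Reactants: 4 1,3-dioxoisoindolin-2-yl 2-(4-bromo-3-methoxyphenoxy)-2-methylpropanoate; 5 acetylene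
Product: 6 6-bromo-7-methoxy-2,2-dimethyl-2H-chromene
Conditions: fac-Ir(ppy)3 (1 mol%), 5 (1 atm, balloon, solution presaturated), DMSO, blue LEDs (450 nm), rt
Reagents that add atoms: none
Why: Proposed new method: photoexcited fac-Ir(ppy)3 transfers one electron to the N-acyloxyphthalimide, which loses CO2 and phthalimide anion to give the tertiary α-aryloxyalkyl radical at the future C2 (stabilised by the O1 lone pair); this nucleophilic radical adds to acetylene, the σ-vinyl radical so formed at the future C4 attacks the arene carbon ortho to O1, and the cyclohexadienyl radical is oxidised by Ir(IV) and deprotonated by the phthalimide anion, so that the whole cycle is redox-neutral. The closest known reaction types are the photoredox decarboxylative addition/homolytic aromatic substitution cascades of redox-active esters with substituted alkynes and acrylamides, and the photoredox additions of nucleophilic carbon radicals to acetylene gas at 1 atm; their combination into a pyran annulation of an aryl ether has not been shown. The pyran ring closes by 6-endo attack of the vinyl radical on the ortho carbon (C4a); the competing 5-exo attack at the ipso carbon (C8a) could only go on by expelling an alkoxyl radical and should therefore be reversible. No stereocentre is formed, and the cis C3=C4 geometry follows from the ring size together with the fast inversion of the vinyl radical. The step needs regioselection between the two carbons ortho to the ether oxygen, and the methoxy group that flanks one of them should steer closure to the unhindered carbon para to it, which gives the 6-bromo-7-methoxy pattern. It also needs addition to acetylene to outrun oxidation or reduction of the C2 radical, which an acetylene-saturated DMSO solution, a low catalyst loading and moderate light intensity should secure.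

Step 4
Reactants: 6 6-bromo-7-methoxy-2,2-dimethyl-2H-chromene; 7 potassium vinyltrifluoroborate
Product: 8 6-ethenyl-7-methoxy-2,2-dimethyl-2H-chromene
Conditions: PdCl2(dppf) (3 mol%), Cs2CO3 (3 equiv), THF/H2O (9:1), 80 °C
Reagents that add atoms: none
Why: Suzuki–Miyaura vinylation of an electron-rich aryl bromide with a vinyltrifluoroborate; oxidative addition occurs only at C6–Br and the hindered chromene C3=C4 bond is inert.

Step 5
Reactants: 8 6-ethenyl-7-methoxy-2,2-dimethyl-2H-chromene; 9 ethylene
Product: 10 (S)-6-(but-3-en-2-yl)-7-methoxy-2,2-dimethyl-2H-chromene
Conditions: 9 (1 atm), [(η3-allyl)NiBr]2 (1 mol%), BINOL-derived N,N-bis(1-phenylethyl)phosphoramidite (2 mol%), NaBArF4 (2.5 mol%), CH2Cl2, −78 °C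
Reagents that add atoms: none
Why: Ni-catalysed asymmetric hydrovinylation of a vinylarene: the cationic Ni–H adds in the Markovnikov sense to give an η3-benzyl nickel species, ethylene inserts and β-hydride elimination releases the 3-arylbut-1-ene; the chiral phosphoramidite on nickel selects the face of the benzylic carbon and so sets the (S) centre, and the low temperature should prevent isomerisation of the product and reaction at the hindered C3=C4 bond.

Step 6
Reactants: 10 (S)-6-(but-3-en-2-yl)-7-methoxy-2,2-dimethyl-2H-chromene; 8 6-ethenyl-7-methoxy-2,2-dimethyl-2H-chromene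
Product: 11 (S,E)-7-methoxy-6-[3-(7-methoxy-2,2-dimethyl-2H-chromen-6-yl)but-1-en-1-yl]-2,2-dimethyl-2H-chromene
Conditions: 8 (3 equiv), Hoveyda–Grubbs II catalyst (5 mol%), 1,4-benzoquinone (10 mol%), CH2Cl2, 40 °C, argon sweep
Reagents that add atoms: none
Why: Olefin cross-metathesis between an α-branched terminal alkene (slow to homodimerise) and a styrene used in excess; loss of ethylene drives the reaction, the styrenyl alkene should form as the E isomer under thermodynamic control, the hindered cyclic C3=C4 bonds should not open productively, and benzoquinone suppresses Ru–H migration of the double bond so the stereocentre is not touched.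

**Compound list**

1 | 4-bromo-3-methoxyphenol | COc1cc(O)ccc1Br | starting material
2 | 2-bromo-2-methylpropanoic acid | CC(C)(Br)C(=O)O | starting material
3 | 2-(4-bromo-3-methoxyphenoxy)-2-methylpropanoic acid | COc1cc(OC(C)(C)C(=O)O)ccc1Br | intermediate
4 | 1,3-dioxoisoindolin-2-yl 2-(4-bromo-3-methoxyphenoxy)-2-methylpropanoate | COc1cc(OC(C)(C)C(=O)ON2C(=O)c3ccccc3C2=O)ccc1Br | intermediate
5 | acetylene (ethyne) | C#C | starting material
6 | 6-bromo-7-methoxy-2,2-dimethyl-2H-chromene | COc1cc2c(cc1Br)C=CC(C)(C)O2 | intermediate
7 | potassium vinyltrifluoroborate | C=C[B-](F)(F)F.[K+] | starting material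
8 | 6-ethenyl-7-methoxy-2,2-dimethyl-2H-chromene | COc1cc2c(cc1C=C)C=CC(C)(C)O2 | intermediate
9 | ethylene | C=C | starting material
10 | (S)-6-(but-3-en-2-yl)-7-methoxy-2,2-dimethyl-2H-chromene | C=C[C@H](C)c1cc2c(cc1OC)OC(C)(C)C=C2 | intermediate
11 | (S,E)-7-methoxy-6-[3-(7-methoxy-2,2-dimethyl-2H-chromen-6-yl)but-1-en-1-yl]-2,2-dimethyl-2H-chromene | COc1cc2c(cc1/C=C/[C@H](C)c1cc3c(cc1OC)OC(C)(C)C=C3)C=CC(C)(C)O2 | target

**Summary**

Total step count: 6. Longest linear sequence: 6 steps (1 → 3 → 4 → 6 → 8 → 10 → 11); compound 8 is used twice.

**Steps most likely to fail**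

1. Step 3 (proposed new method). The C2 radical may be oxidised to the oxocarbenium ion or reduced before it adds to acetylene, and ring closure may also occur at the carbon between the two oxygens, eroding regiocontrol. Fallback with known chemistry: it sets out from 1 and returns to the route at 6. Phenol 1 is O-alkylated with 3-chloro-3-methylbut-1-yne (K2CO3, KI, acetone, reflux) to give 1-bromo-2-methoxy-4-[(2-methylbut-3-yn-2-yl)oxy]benzene F1. Heating F1 in N,N-diethylaniline at about 190 °C (aromatic propargyl Claisen rearrangement, 1,5-hydrogen shift, oxa-6π electrocyclisation) should give 6.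

2. Step 5. The cationic nickel hydride may oligomerise the electron-rich styrene, enantioselection may be poor for an ortho-methoxy vinylarene, or the product may isomerise to the conjugated internal alkene. Fallback: it sets out from 8 and returns at 10. Cross-metathesis of 8 with diethyl allyl phosphate (Hoveyda–Grubbs II catalyst, CH2Cl2, 40 °C) gives (E)-diethyl 3-(7-methoxy-2,2-dimethyl-2H-chromen-6-yl)prop-2-en-1-yl phosphate F2. Copper-catalysed enantioselective SN2′ methylation of F2 (Me2Zn, chiral N-heterocyclic carbene–copper catalyst, THF, −15 °C) places the methyl group on the benzylic carbon and gives 10.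

3. Step 6. The ortho-methoxybenzylidene may chelate and sequester the ruthenium, the styrene may homodimerise, or Ru–H may move the terminal double bond into conjugation and erase the stereocentre. Fallback: it sets out from 10 and returns at 11. Cross-metathesis of 10 with vinylboronic acid pinacol ester (Hoveyda–Grubbs II catalyst, CH2Cl2, 40 °C) gives (S,E)-2-[3-(7-methoxy-2,2-dimethyl-2H-chromen-6-yl)but-1-en-1-yl]-4,4,5,5-tetramethyl-1,3,2-dioxaborolane F3. Suzuki–Miyaura coupling of F3 with bromide 6 (PdCl2(dppf), K3PO4, THF/H2O, 60 °C) fixes the E geometry and gives 11.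

**Further compounds**

F1 | step 3 | 1-bromo-2-methoxy-4-[(2-methylbut-3-yn-2-yl)oxy]benzene | COc1cc(OC(C)(C)C#C)ccc1Br
F2 | step 5 | (E)-diethyl 3-(7-methoxy-2,2-dimethyl-2H-chromen-6-yl)prop-2-en-1-yl phosphate | CCOP(=O)(OCC)OC/C=C/c1cc2c(cc1OC)OC(C)(C)C=C2
F3 | step 6 | (S,E)-2-[3-(7-methoxy-2,2-dimethyl-2H-chromen-6-yl)but-1-en-1-yl]-4,4,5,5-tetramethyl-1,3,2-dioxaborolane | CC1(C)OB(/C=C/[C@H](C)c2cc3c(cc2OC)OC(C)(C)C=C3)OC1(C)C
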